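The numbers in the tables are simulated with constants of no real substance; noise was put on by code.

Late in Saturday's run the free monomer is still falling, from 14.9% at 5.00 d to 12.0% at 6.00 d, and the way that fall slows gives you the number you want.

| flask | free monomer | protic impurity | initiator | remark | time |
|---|---|---|---|---|---|
| Saturday's | 1 M (fed, over 2.0 h) | 0.075 M | 3 mM | run made earlier; the fed solution adds 0.25 times the starting volume |  |
| Tuesday's | 2.2 M (fed, over 2.0 h) | 0.075 M | 3 mM | run made earlier; the fed solution adds 0.25 times the starting volume |  |
| flask | 1.5 M (fed, over 2.0 h) | 0.0750 M | 3.0 mM | the fed solution adds 0.25 times the starting volume | 10 d |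

- Saturday's (time / d: monomer in chains / %, free monomer / %): 0.417: 17.4, 75.4; 1.25: 42.7, 50.5; 2.00: 55.7, 37.2; 3.00: 66.5, 25.8; 5.00: 78.8, 14.9; 6.00: 81.2, 12.0
- Tuesday's (time / d: monomer in chains / %, free monomer / %): 1.04: 38.0, 58.9; 2.08: 59.3, 36.5; 3.00: 70.0, 26.3; 4.00: 76.8, 19.4; 5.00: 82.0, 14.7; 6.00: 84.9, 13.5

(each reading ± 0.5 percentage points)

1. average number of monomer units in a chain (living and dead chains, two that joined counted as one) at 10 d
2. part of the free monomer that has reacted at 10 d

- amounts are per litre of the starting volume; all of the dose is in the solution fed
- the average divides the monomer in chains by the number of chains, living and dead together; two radicals that join make one chain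
- the numbers in the tables scatter with a standard deviation of 0.5 percentage points
- the earlier runs do not show the number of chains; that part of a forecast is a guess

Saturday's two columns stand 6.80% short of the charge, near the 7.50% that c(protic impurity)/c(free monomer) gives. So I count one free monomer lost per impurity, which is 5.00% in your flask.

Against what remains, the logarithmic fall of free monomer on Saturday is 1.27 by 3.00 d and 2.05 by 6.00 d, so the second stretch adds 0.780, less than the first. That second stretch keeps a factor 0.608 of the first. I assume that radicals die in pairs and stand at a steady level; the rate then follows the square root of c(initiator), and c(initiator) falls by that factor squared per stretch.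

I assume each initiator gives two radicals; two that join make one chain, so my chain count is the initiator spent per starting litre. The runs do not show it, so this is a guess.

Initiator left at 10 d: 3.63%

Chain count: 2.89 mM

Free monomer left, adding the shrinking stretches: 6.83%, so c is 93.2%

Degree of polymerisation, dp: 457

The forecast gave dp 690 (400 to 850) and c 94% (92.5% to 95.5%), adding “The chain count is a guess”, so my dp is lower than its figure.

The flask gives dp 455 and c 93.2%.

    initiator → 2 initiating radical (k = 2.40 × 10⁻⁴ min⁻¹)
    free monomer + initiating radical → growing radical + monomer in chains (k = 13000 M⁻¹ s⁻¹)
    free monomer + growing radical → monomer in chains + growing radical, rate k3*[growing radical]*[free monomer] (k = 31000 M⁻¹ min⁻¹)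
    2 growing radical → dead chain (k = 6.20 × 10⁷ M⁻¹ s⁻¹)
    protic impurity + free monomer → quenched substrate (k = 0.0120 M⁻¹ min⁻¹)

At 10.0 d the flask holds 0.00232 M of dead chain, which in the volume grown by the feed is 2.91 mM per starting litre, against my 2.89 mM. The neighbour with 0.30 M of protic impurity has 3.2% of its initiator left, as the flask has 3.2%, so I keep 2.89 mM. Its quenched share reckons to 20.0%, and with 5.68% free monomer left that puts 74.3% in chains and dp at 386. That neighbour gave 74.3% in chains and dp 384.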